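**Plan**
- Retrosynthetic cuts, in order: (a) in the 2-methyl-2,3-dihydro-4H-pyran-4-one ring (ring C; primed locants O1', C2'–C6', with C6' on coumarin C3) the bonds C5'–C4' and O1'–C2'; (b) the coumarin C3=C4 bond and lactone C–O bond; (c) the aryl–CH bond of the side chain and the ring C–CH3 and C–CHO bonds.
- Enabling feature: ring C is a cyclic vinylogous ester, the O-alkylated enolate of a 1,3-diketone. O1', C6' and C5' are the oxygen, carbonyl carbon and methyl carbon of a 3-acetylcoumarin (a C,O-bis-nucleophile). C4', C3' and C2' form a 3-oxybutanoyl bis-electrophile, which the strained ring of β-butyrolactone delivers in one piece.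
- Forward order: benzene ring A from 5-bromoresorcinol; side chain; two methyls and the formyl group by metalation; pyranone ring B by Knoevenagel condensation; ring C last; one deprotection.
- Stereochemistry: the benzylic centre comes from (2R,3R)-2,3-epoxybutane (SN2 opening); the carbinol centre from Mitsunobu inversion; C2' from (S)-β-butyrolactone with SN2 inversion.
- Helpers: MOM and TBS groups (removed in step 13) and a mesylate made and expelled within step 12.

Key step: step 12

Remark: (2R,3R)-2,3-epoxybutane and both enantiomers of β-butyrolactone are taken to be commercial in enantiopure form.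

**Step 1**
Reactants: 1 5-bromobenzene-1,3-diol
Product: 2 1-bromo-3,5-bis(methoxymethoxy)benzene
Conditions: MOMCl, i-Pr2NEt, CH2Cl2, 0 °C to rt
Reagents that add atoms: chloromethyl methyl ether (MOMCl), COCCl
Why: O-alkylation of both phenols gives acetals that survive organomagnesium and organolithium reagents and later direct ortho-lithiation.

**Step 2**
Reactants: 2 1-bromo-3,5-bis(methoxymethoxy)benzene; 3 (2R,3R)-2,3-epoxybutane
Product: 5 (2R,3R)-3-[3,5-bis(methoxymethoxy)phenyl]butan-2-ol, via aryl Grignard reagent 4 (not isolated)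
Conditions: Mg, THF, 50 °C; then CuI (10 mol %), 3, −30 to 0 °C; aq. NH4Cl
Reagents that add atoms: none
Why: Copper-catalysed SN2 opening of the C2-symmetric trans-epoxide by the aryl Grignard reagent should proceed with inversion at the attacked carbon, setting the benzylic (R) centre and leaving the (R) carbinol untouched; the two epoxide carbons are equivalent, so no regiochemical issue arises.

**Step 3**
Reactants: 5 (2R,3R)-3-[3,5-bis(methoxymethoxy)phenyl]butan-2-ol
Product: 6 (2S,3R)-3-[3,5-bis(methoxymethoxy)phenyl]butan-2-yl 4-nitrobenzoate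
Conditions: 4-nitrobenzoic acid, PPh3, DIAD, toluene, 0 °C to rt
Reagents that add atoms: 4-nitrobenzoic acid, O=C(O)c1ccc(cc1)[N+](=O)[O-]
Why: Mitsunobu esterification should invert the carbinol centre by SN2 displacement of the oxyphosphonium ion, giving the (2S,3R) relationship of the target.

**Step 4**
Reactants: 6 (2S,3R)-3-[3,5-bis(methoxymethoxy)phenyl]butan-2-yl 4-nitrobenzoate
Product: 7 (2S,3R)-3-[3,5-bis(methoxymethoxy)phenyl]butan-2-ol
Conditions: K2CO3 (cat.), MeOH, rt
Reagents that add atoms: none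
Why: Base-catalysed methanolysis of the activated ester should free the alcohol without touching the acetals or either stereocenter.

**Step 5**
Reactants: 7 (2S,3R)-3-[3,5-bis(methoxymethoxy)phenyl]butan-2-ol
Product: 8 tert-butyl{[(2S,3R)-3-[3,5-bis(methoxymethoxy)phenyl]butan-2-yl]oxy}dimethylsilane
Conditions: TBSCl, imidazole, DMF, 40 °C
Reagents that add atoms: tert-butyldimethylsilyl chloride (TBSCl), CC(C)(C)[Si](C)(C)Cl
Why: Silylation masks the secondary alcohol as an ether that tolerates alkyllithiums, NBS, MgBr2 and amide bases, and prevents lactol formation with the later formyl group.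

**Step 6**
Reactants: 8 tert-butyl{[(2S,3R)-3-[3,5-bis(methoxymethoxy)phenyl]butan-2-yl]oxy}dimethylsilane
Product: 10 tert-butyl{[(2S,3R)-3-[3,5-bis(methoxymethoxy)-4-methylphenyl]butan-2-yl]oxy}dimethylsilane, via aryllithium 9 (not isolated)
Conditions: n-BuLi, THF, 0 °C; MeI, 0 °C to rt
Reagents that add atoms: iodomethane (MeI), CI
Why: Directed ortho-metalation should occur at the ring carbon flanked by both OMOM groups, the most acidic and doubly coordinated site, and MeI alkylates the aryllithium.

**Step 7**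
Reactants: 10 tert-butyl{[(2S,3R)-3-[3,5-bis(methoxymethoxy)-4-methylphenyl]butan-2-yl]oxy}dimethylsilane
Product: 11 tert-butyl{[(2S,3R)-3-[2,6-dibromo-3,5-bis(methoxymethoxy)-4-methylphenyl]butan-2-yl]oxy}dimethylsilane
Conditions: NBS (2.1 equiv), MeCN, 0 °C to rt, dark
Reagents that add atoms: N-bromosuccinimide (NBS), O=C1CCC(=O)N1Br
Why: Electrophilic aromatic bromination should fill the only two ring C–H positions left, each ortho and para to an acetal oxygen.

**Step 8**
Reactants: 11 tert-butyl{[(2S,3R)-3-[2,6-dibromo-3,5-bis(methoxymethoxy)-4-methylphenyl]butan-2-yl]oxy}dimethylsilane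
Product: 13 tert-butyl{[(2S,3R)-3-[2-bromo-3,5-bis(methoxymethoxy)-4,6-dimethylphenyl]butan-2-yl]oxy}dimethylsilane, via bromo aryllithium 12 (not isolated)
Conditions: n-BuLi (1.05 equiv), THF, −78 °C; MeI, −78 °C to rt
Reagents that add atoms: iodomethane (MeI), CI
Why: Lithium–bromine exchange with one equivalent of n-BuLi should replace only one bromine, since the monolithio arene resists a second exchange; the two bromines are interconverted by rotation about the aryl–CH bond, so one product results.

**Step 9**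
Reactants: 13 tert-butyl{[(2S,3R)-3-[2-bromo-3,5-bis(methoxymethoxy)-4,6-dimethylphenyl]butan-2-yl]oxy}dimethylsilane
Product: 15 2-[(2R,3S)-3-{[tert-butyl(dimethyl)silyl]oxy}butan-2-yl]-4,6-bis(methoxymethoxy)-3,5-dimethylbenzaldehyde, via aryllithium 14 (not isolated)
Conditions: n-BuLi, THF, −78 °C; DMF, −78 to 0 °C; aq. NH4Cl
Reagents that add atoms: N,N-dimethylformamide (DMF), CN(C)C=O
Why: A second lithium–bromine exchange followed by formylation of the aryllithium with DMF places the formyl group at the last ring position with no regiochemical ambiguity.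

**Step 10**
Reactants: 15 2-[(2R,3S)-3-{[tert-butyl(dimethyl)silyl]oxy}butan-2-yl]-4,6-bis(methoxymethoxy)-3,5-dimethylbenzaldehyde
Product: 16 2-[(2R,3S)-3-{[tert-butyl(dimethyl)silyl]oxy}butan-2-yl]-6-hydroxy-4-(methoxymethoxy)-3,5-dimethylbenzaldehyde
Conditions: MgBr2·OEt2, Et2O/CH2Cl2, 0 °C to rt; aq. NH4Cl
Reagents that add atoms: none
Why: Chelation of divalent magnesium between the formyl oxygen and the neighbouring acetal oxygen should activate only the ortho OMOM group for bromide-assisted acetal cleavage, leaving the para OMOM group and the silyl ether in place.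

**Step 11**
Reactants: 16 2-[(2R,3S)-3-{[tert-butyl(dimethyl)silyl]oxy}butan-2-yl]-6-hydroxy-4-(methoxymethoxy)-3,5-dimethylbenzaldehyde; 17 ethyl acetoacetate
Product: 18 3-acetyl-5-[(2R,3S)-3-{[tert-butyl(dimethyl)silyl]oxy}butan-2-yl]-7-(methoxymethoxy)-6,8-dimethyl-2H-chromen-2-one
Conditions: piperidine (cat.), AcOH (cat.), EtOH, 60 °C
Reagents that add atoms: none
Why: Knoevenagel condensation of the salicylaldehyde with the active methylene of 17, followed by lactonisation of the phenol onto the ester, should close ring B and deliver the 3-acetyl group.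

**Step 12**
Reactants: 18 3-acetyl-5-[(2R,3S)-3-{[tert-butyl(dimethyl)silyl]oxy}butan-2-yl]-7-(methoxymethoxy)-6,8-dimethyl-2H-chromen-2-one; 19 (S)-β-butyrolactone [(4S)-4-methyloxetan-2-one]
Product: 23 5-[(2R,3S)-3-{[tert-butyl(dimethyl)silyl]oxy}butan-2-yl]-7-(methoxymethoxy)-6,8-dimethyl-3-[(2R)-2-methyl-4-oxo-3,4-dihydro-2H-pyran-6-yl]-2H-chromen-2-one, via lithium enolate 20 (not isolated), via dilithium alkoxide diketonate 21 (not isolated), via lithium diketonate mesylate 22 (not isolated)
Conditions: LiN(SiMe3)2 (1.05 equiv), THF, −78 °C; 19, −78 to −30 °C; LiN(SiMe3)2 (1.0 equiv), then Ms2O (1.05 equiv), −78 to 0 °C; DMPU, 0 to 40 °C; aq. NH4Cl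
Reagents that add atoms: none
Why: Proposed new method: the kinetic lithium enolate 20 of the acetyl group should attack the strained acyl carbon of 19 through its carbon (acyl–oxygen cleavage, forming C5'–C4'), and a second equivalent of base gives the alkoxide/diketonate 21, whose harder alkoxide is mesylated by Ms2O before the diketonate oxygen that was the acetyl oxygen displaces the mesylate (forming O1'–C2'). The closest known reaction types are the Claisen-type opening of β-lactones by lithium ester enolates to δ-hydroxy-β-keto esters and the intramolecular O-alkylation of 1,3-dicarbonyl enolates; running both in one flask with stereochemical inversion is the unproven part. The only ring closed is ring C, by a 6-(enolendo)-exo-tet SN2 attack of the enolate oxygen, whereas C-alkylation would need a four-membered ring and is excluded. The new stereocenter C2' is controlled by the (S) centre of the lactone, which the SN2 step should invert to (R). The step needs substitution to beat E1cB elimination to a crotonyl diketone, which would reclose without stereocontrol; this is secured because the leaving group is installed only after the C–C bond exists and the diketone is held as its monoanion, so deprotonation at C3' would require a dianion. Ms2O brings in no nucleophilic halide, the secondary lactone carbon resists direct alkyl–oxygen attack by the hard enolate, and DMPU loosens the lithium chelate so the enolate oxygen can reach C2'.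

**Step 13**
Reactants: 23 5-[(2R,3S)-3-{[tert-butyl(dimethyl)silyl]oxy}butan-2-yl]-7-(methoxymethoxy)-6,8-dimethyl-3-[(2R)-2-methyl-4-oxo-3,4-dihydro-2H-pyran-6-yl]-2H-chromen-2-one
Product: 24 7-hydroxy-5-[(2R,3S)-3-hydroxybutan-2-yl]-6,8-dimethyl-3-[(2R)-2-methyl-4-oxo-3,4-dihydro-2H-pyran-6-yl]-2H-chromen-2-one
Conditions: aq. HCl (3 M), THF, rt
Reagents that add atoms: none
Why: Aqueous acid should hydrolyse the aryl MOM acetal and the secondary silyl ether in one operation while the lactone, the vinylogous ester and the three stereocenters persist; base is avoided because it could open ring C by retro-oxa-Michael reaction and epimerise C2'.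

**Compound list**
1 | 5-bromobenzene-1,3-diol | Oc1cc(O)cc(Br)c1 | starting material
2 | 1-bromo-3,5-bis(methoxymethoxy)benzene | COCOc1cc(OCOC)cc(Br)c1 | intermediate
3 | (2R,3R)-2,3-epoxybutane | C[C@H]1O[C@@H]1C | starting material
4 | [3,5-bis(methoxymethoxy)phenyl]magnesium bromide | COCOc1cc(OCOC)cc([Mg]Br)c1 | intermediate
5 | (2R,3R)-3-[3,5-bis(methoxymethoxy)phenyl]butan-2-ol | COCOc1cc(OCOC)cc(c1)[C@@H](C)[C@@H](C)O | intermediate
6 | (2S,3R)-3-[3,5-bis(methoxymethoxy)phenyl]butan-2-yl 4-nitrobenzoate | COCOc1cc(OCOC)cc(c1)[C@@H](C)[C@H](C)OC(=O)c1ccc(cc1)[N+](=O)[O-] | intermediate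
7 | (2S,3R)-3-[3,5-bis(methoxymethoxy)phenyl]butan-2-ol | COCOc1cc(OCOC)cc(c1)[C@@H](C)[C@H](C)O | intermediate
8 | tert-butyl{[(2S,3R)-3-[3,5-bis(methoxymethoxy)phenyl]butan-2-yl]oxy}dimethylsilane | COCOc1cc(OCOC)cc(c1)[C@@H](C)[C@H](C)O[Si](C)(C)C(C)(C)C | intermediate
9 | {4-[(2R,3S)-3-{[tert-butyl(dimethyl)silyl]oxy}butan-2-yl]-2,6-bis(methoxymethoxy)phenyl}lithium | COCOc1cc(cc(OCOC)c1[Li])[C@@H](C)[C@H](C)O[Si](C)(C)C(C)(C)C | intermediate
10 | tert-butyl{[(2S,3R)-3-[3,5-bis(methoxymethoxy)-4-methylphenyl]butan-2-yl]oxy}dimethylsilane | COCOc1cc(cc(OCOC)c1C)[C@@H](C)[C@H](C)O[Si](C)(C)C(C)(C)C | intermediate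
11 | tert-butyl{[(2S,3R)-3-[2,6-dibromo-3,5-bis(methoxymethoxy)-4-methylphenyl]butan-2-yl]oxy}dimethylsilane | COCOc1c(Br)c(c(Br)c(OCOC)c1C)[C@@H](C)[C@H](C)O[Si](C)(C)C(C)(C)C | intermediate
12 | {3-bromo-2-[(2R,3S)-3-{[tert-butyl(dimethyl)silyl]oxy}butan-2-yl]-4,6-bis(methoxymethoxy)-5-methylphenyl}lithium | COCOc1c([Li])c(c(Br)c(OCOC)c1C)[C@@H](C)[C@H](C)O[Si](C)(C)C(C)(C)C | intermediate
13 | tert-butyl{[(2S,3R)-3-[2-bromo-3,5-bis(methoxymethoxy)-4,6-dimethylphenyl]butan-2-yl]oxy}dimethylsilane | COCOc1c(C)c(c(Br)c(OCOC)c1C)[C@@H](C)[C@H](C)O[Si](C)(C)C(C)(C)C | intermediate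
14 | {2-[(2R,3S)-3-{[tert-butyl(dimethyl)silyl]oxy}butan-2-yl]-4,6-bis(methoxymethoxy)-3,5-dimethylphenyl}lithium | COCOc1c(C)c(c([Li])c(OCOC)c1C)[C@@H](C)[C@H](C)O[Si](C)(C)C(C)(C)C | intermediate
15 | 2-[(2R,3S)-3-{[tert-butyl(dimethyl)silyl]oxy}butan-2-yl]-4,6-bis(methoxymethoxy)-3,5-dimethylbenzaldehyde | COCOc1c(C)c(c(C=O)c(OCOC)c1C)[C@@H](C)[C@H](C)O[Si](C)(C)C(C)(C)C | intermediate
16 | 2-[(2R,3S)-3-{[tert-butyl(dimethyl)silyl]oxy}butan-2-yl]-6-hydroxy-4-(methoxymethoxy)-3,5-dimethylbenzaldehyde | COCOc1c(C)c(c(C=O)c(O)c1C)[C@@H](C)[C@H](C)O[Si](C)(C)C(C)(C)C | intermediate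
17 | ethyl acetoacetate (ethyl 3-oxobutanoate) | CCOC(=O)CC(C)=O | starting material
18 | 3-acetyl-5-[(2R,3S)-3-{[tert-butyl(dimethyl)silyl]oxy}butan-2-yl]-7-(methoxymethoxy)-6,8-dimethyl-2H-chromen-2-one | Cc1c(OCOC)c(C)c2oc(=O)c(C(C)=O)cc2c1[C@@H](C)[C@H](C)O[Si](C)(C)C(C)(C)C | intermediate
19 | (S)-β-butyrolactone [(4S)-4-methyloxetan-2-one] | C[C@H]1CC(=O)O1 | starting material
20 | lithium enolate of 18 (lithium 1-(coumarin-3-yl)ethenolate) | Cc1c(OCOC)c(C)c2oc(=O)c(C(=C)O[Li])cc2c1[C@@H](C)[C@H](C)O[Si](C)(C)C(C)(C)C | intermediate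
21 | dilithium salt (alkoxide and diketonate) of the 3-[(5S)-5-hydroxy-3-oxohexanoyl]coumarin derived from 18 | Cc1c(OCOC)c(C)c2oc(=O)c(C(O[Li])=CC(=O)C[C@H](C)O[Li])cc2c1[C@@H](C)[C@H](C)O[Si](C)(C)C(C)(C)C | intermediate
22 | lithium diketonate of the 3-[(5S)-5-(methanesulfonyloxy)-3-oxohexanoyl]coumarin derived from 18 | Cc1c(OCOC)c(C)c2oc(=O)c(C(O[Li])=CC(=O)C[C@H](C)OS(C)(=O)=O)cc2c1[C@@H](C)[C@H](C)O[Si](C)(C)C(C)(C)C | intermediate
23 | 5-[(2R,3S)-3-{[tert-butyl(dimethyl)silyl]oxy}butan-2-yl]-7-(methoxymethoxy)-6,8-dimethyl-3-[(2R)-2-methyl-4-oxo-3,4-dihydro-2H-pyran-6-yl]-2H-chromen-2-one | Cc1c(OCOC)c(C)c2oc(=O)c(C3=CC(=O)C[C@@H](C)O3)cc2c1[C@@H](C)[C@H](C)O[Si](C)(C)C(C)(C)C | intermediate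
24 | 7-hydroxy-5-[(2R,3S)-3-hydroxybutan-2-yl]-6,8-dimethyl-3-[(2R)-2-methyl-4-oxo-3,4-dihydro-2H-pyran-6-yl]-2H-chromen-2-one | Cc1c(O)c(C)c2oc(=O)c(C3=CC(=O)C[C@@H](C)O3)cc2c1[C@@H](C)[C@H](C)O | target

**Step count**
Total: 13 steps. Longest linear sequence: 13 steps (1 to 24; compounds 3, 17 and 19 are bought).

**Steps most likely to fail**

1. Step 12 (proposed new method). Elimination of the mesylate, or slow O-alkylation by the tightly chelated lithium diketonate followed by non-selective oxa-Michael reclosure, would erode the configuration at C2'. Sulfonylation at the diketonate oxygen and conjugate self-addition of the enolate to C4 of a second coumarin are further risks. Fallback with known chemistry, setting out from 18: the lithium enolate 20 (LiN(SiMe3)2, THF, −78 °C) would be acylated by the enantiomeric lactone, commercial (R)-β-butyrolactone (C[C@@H]1CC(=O)O1), and quenched with aq. NH4Cl to isolate the δ-hydroxy-β-diketone 5-[(2R,3S)-3-{[tert-butyl(dimethyl)silyl]oxy}butan-2-yl]-3-[(5R)-5-hydroxy-3-oxohexanoyl]-7-(methoxymethoxy)-6,8-dimethyl-2H-chromen-2-one F1. Aqueous HCl in THF would then effect the classical hemiketalisation–dehydration of a δ-hydroxy-β-diketone to the dihydropyranone, closing O1'–C6' with retention at the carbinol carbon, and would remove both protecting groups at the same time. The sequence comes back to the route at the target 24.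

2. Step 10. Poor discrimination between the two acetals (loss of both, or partial loss of the silyl ether) would give mixtures. Fallback, setting out from 15: both MOM groups would be removed on purpose with TFA in wet CH2Cl2 at 0 °C, where the hindered secondary silyl ether should survive, to give 2-[(2R,3S)-3-{[tert-butyl(dimethyl)silyl]oxy}butan-2-yl]-4,6-dihydroxy-3,5-dimethylbenzaldehyde F2. Knoevenagel condensation with 17 under the conditions of step 11 would give 3-acetyl-5-[(2R,3S)-3-{[tert-butyl(dimethyl)silyl]oxy}butan-2-yl]-7-hydroxy-6,8-dimethyl-2H-chromen-2-one F3. Its phenol would be re-protected with MOMCl and i-Pr2NEt, coming back to the route at 18.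

3. Step 3. Elimination toward the conjugated alkene, or incomplete inversion at the hindered carbinol through aryl participation, would lower the diastereomeric purity. Fallback, setting out from 5: oxidation with Dess–Martin periodinane (NaHCO3 buffer, CH2Cl2) would give (3R)-3-[3,5-bis(methoxymethoxy)phenyl]butan-2-one F4. Reduction with LiBH(s-Bu)3 in THF at −78 °C, with Felkin–Anh attack anti to the aryl group, should give the (2S,3R) alcohol, coming back to the route at 7.

**Further compounds**
F1 | step 12 | 5-[(2R,3S)-3-{[tert-butyl(dimethyl)silyl]oxy}butan-2-yl]-3-[(5R)-5-hydroxy-3-oxohexanoyl]-7-(methoxymethoxy)-6,8-dimethyl-2H-chromen-2-one | Cc1c(OCOC)c(C)c2oc(=O)c(C(=O)CC(=O)C[C@@H](C)O)cc2c1[C@@H](C)[C@H](C)O[Si](C)(C)C(C)(C)C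
F2 | step 10 | 2-[(2R,3S)-3-{[tert-butyl(dimethyl)silyl]oxy}butan-2-yl]-4,6-dihydroxy-3,5-dimethylbenzaldehyde | Oc1c(C)c(c(C=O)c(O)c1C)[C@@H](C)[C@H](C)O[Si](C)(C)C(C)(C)C
F3 | step 10 | 3-acetyl-5-[(2R,3S)-3-{[tert-butyl(dimethyl)silyl]oxy}butan-2-yl]-7-hydroxy-6,8-dimethyl-2H-chromen-2-one | Cc1c(O)c(C)c2oc(=O)c(C(C)=O)cc2c1[C@@H](C)[C@H](C)O[Si](C)(C)C(C)(C)C
F4 | step 3 | (3R)-3-[3,5-bis(methoxymethoxy)phenyl]butan-2-one | COCOc1cc(OCOC)cc(c1)[C@@H](C)C(C)=O
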